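A stall could not by itself tell me what a product cost in nucleophile, for a reversible step also stops with electrophile left. At 1 equiv of nucleophile, Saturday's product stopped near 54% with 34% of electrophile read, and Sunday's stopped near 48% with 26% read. Those product readings stood near half of the nucleophile charged on Saturday and half on Sunday, at two different charges, so I took a price of two nucleophile per product as my working reading. The balance gave a second clue. Its gap read 0.0195 M on Saturday and 0.0175 M on Sunday, both close to the 0.020 M of protic impurity charged.

| flask | electrophile | nucleophile | protic impurity | remark | time |
|---|---|---|---|---|---|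
| Saturday's | 0.15 M | 1 equiv | 0.020 M | run made earlier |  |
| Sunday's | 0.050 M | 1 equiv | 0.020 M | run made earlier |  |
| summer | 0.10 M | 1.00 equiv | 0.0200 M |  | 80 min |
| spring | 0.10 M | 2.00 equiv | 0.0200 M |  | 80 min |
| autumn | 0.10 M | 4.00 equiv | 0.0200 M |  | 80 min |

| run | time / min | electrophile / % | product / % |
|---|---|---|---|
| Saturday's | 5.00 | 44 | 48 |
| Saturday's | 10.0 | 32 | 49 |
| Saturday's | 15.0 | 41 | 53 |
| Saturday's | 20.0 | 34 | 54 |
| Saturday's | 25.0 | 34 | 53 |
| Saturday's | 30.0 | 32 | 49 |
| Sunday's | 2.50 | 60 | 31 |
| Sunday's | 4.00 | 45 | 38 |
| Sunday's | 6.00 | 41 | 41 |
| Sunday's | 10.0 | 30 | 45 |
| Sunday's | 15.0 | 26 | 48 |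
| Sunday's | 30.0 | 19 | 46 |

(each reading ± 2 percentage points)

- the earlier runs were read with a standard deviation of 2 percentage points

- part of the electrophile that has reacted at the end, summer
- part of the electrophile that has reacted at the end, spring
- part of the electrophile that has reacted at the end, autumn
- what raising the equivalents of nucleophile from its lowest to its highest value here does to the part of the electrophile that has reacted (changes below 5 percentage points count as none) (it rises / no change / it falls)

Two extremes of summer solve in the head. At one nucleophile per product, the symmetric case, with no way back, the electrophile reaches 100% reacted. At two per product with an idle impurity, it stops at 50.0%. The readings pointed between them. Sunday's gap was already near the impurity charge at 30.0 min, and summer ran longer, so I let the impurity take its whole charge.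

Half of c(nucleophile) plus c(protic impurity), over c(electrophile), gave 70.0% for summer. I call this the reacted ceiling. It was less than the whole charge, so nucleophile was the limiting reagent in summer. Spring gave 120% and autumn 220%, both more than the whole charge.

I forecast 70% for summer, 99% for spring and 100% for autumn, and for the trend: it rises. My ground was this: “so each product seems to cost two nucleophile”.

    electrophile + nucleophile ⇌ acid set free + product (K = 12.9, k = 5.16 M⁻¹ min⁻¹)
    electrophile + protic impurity → quenched substrate (k = 3.69 M⁻¹ min⁻¹)
    nucleophile + acid set free ⇌ protonated nucleophile, settled at all times (K = 29200 M⁻¹)

Summer reached 71.5% against its ceiling of 70.0%, and it stayed there when given tenfold time. Spring and autumn both reached >99.9%, so the answer to the trend was it rises, by 29 points. In summer, 51.5% stood as product and 20.0% as quenched substrate, while 0.0480 M of protonated nucleophile held the second share of the price. A neighbour of summer with 0.250 equiv of nucleophile had a ceiling of 32.5%. It ended at 34.5% reacted, with 20.0% as quenched substrate and 14.5% as product.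

The earlier runs and the new flask are simulated from invented constants; the scatter is artificial.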